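**Retrosynthetic overview**

1. Numbering used: ring A (the quinone carrying the 2-methoxyphenethyl chain) is C1(=O), C2(OH), C3(CH3), C4(=O), C5 (bond to ring B), C6 (chain). Ring B is C1' (bond to ring A), C2' (phenethyl), C3'(=O), C4'(OH), C5'(CH3), C6'(=O). The last disconnection is the two vinylogous methyl esters at O2 and O4'.
2. The C5–C1' bond is cut as a Stille coupling (ring A as 5-stannylquinone, ring B as 1'-bromoquinone). Ring A is not built six-membered: it comes from Moore ring expansion of a squarate-derived 4-alkynyl-4-(stannyloxy)cyclobutenone (four-membered ring = C1–C4, alkyne = C5/C6), in one flask with the coupling.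
3. Enabling feature: in ring A, C1(=O)–C2(O)=C3(CH3)–C4(=O) is a masked cyclobutenone, and the inter-ring carbon C5 lies between C4 (the former carbinol carbon) and C6 (the alkyne terminus carrying the chain). C5 is therefore the σ-radical carbon of the ring-expanded diradical, and a tin group bound to O4 is delivered to the carbon that must bond to ring B.
4. Ring B comes from the same squarate with the opposite regiochemistry (4-alkenyl-4-hydroxycyclobutenone, 6π ring expansion, oxidation) and is brominated at C1'. Brominating this ring and stannylating ring A keeps Br2 away from the anisole.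
5. Order of ring formation: ring B (step 3), then ring A together with the C5–C1' bond (step 9), then unmasking of the two hydroxyquinones (step 10).

Key step: step 9

Remark: the target SMILES carries no stereodescriptor, so the quinone–quinone axis is taken as configurationally unassigned; every cyclobutenone intermediate is racemic and its single stereocentre is destroyed in the ring expansion.

**Route**

Step 1
Reactants: 1 dimethyl squarate (3,4-dimethoxycyclobut-3-ene-1,2-dione)
Product: 3 3-methoxy-4-methylcyclobut-3-ene-1,2-dione, via lithium alkoxide 2 (not isolated)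
Conditions: MeLi, THF, −78 °C; then conc. HCl, CH2Cl2, rt
Reagents that add atoms: methyllithium [Li]C; water O
Why: 1,2-addition of MeLi to one squarate carbonyl, then acid-induced ionisation of the tertiary carbinol to the methoxy-stabilised cyclobutenyl cation and hydrolysis at its far end (the standard squarate-to-alkylcyclobutenedione sequence), should give 3.

Step 2
Reactants: 4 2-bromo-4-phenylbut-1-ene; 3 3-methoxy-4-methylcyclobut-3-ene-1,2-dione
Product: 7 4-hydroxy-3-methoxy-2-methyl-4-(4-phenylbut-1-en-2-yl)cyclobut-2-en-1-one (racemic), via vinyllithium 5 (not isolated), via lithium alkoxide 6 (not isolated)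
Conditions: 4, t-BuLi (2 equiv), Et2O, −78 °C; then 3, THF, −78 °C; NH4Cl (aq)
Reagents that add atoms: none
Why: Br/Li exchange gives the α-substituted vinyllithium, which should add 1,2 to the more electrophilic ketone of 3 (the carbonyl next to the methoxy-bearing carbon, the other being a vinylogous ester), the established regiochemistry for organolithium addition to 3-alkoxy-4-alkylcyclobutenediones; the carbinol centre forms racemic and is destroyed in step 3.

Step 3
Reactants: 7 4-hydroxy-3-methoxy-2-methyl-4-(4-phenylbut-1-en-2-yl)cyclobut-2-en-1-one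
Product: 9 2-methoxy-3-methyl-6-(2-phenylethyl)cyclohexa-2,5-diene-1,4-dione, via hydroquinone 8 (not isolated)
Conditions: PhMe, 110 °C; then Ag2O, rt
Reagents that add atoms: none
Why: thermal 4π-electrocyclic ring opening (hydroxyl rotating outward), 6π-electrocyclisation of the dienylketene and tautomerisation (the squarate-based ring expansion of 4-alkenyl-4-hydroxycyclobutenones) should give the hydroquinone, which Ag2O oxidises to the quinone.

Step 4
Reactants: 9 2-methoxy-3-methyl-6-(2-phenylethyl)cyclohexa-2,5-diene-1,4-dione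
Product: 11 5-bromo-2-methoxy-3-methyl-6-(2-phenylethyl)cyclohexa-2,5-diene-1,4-dione, via trans-dibromide 10 (not isolated)
Conditions: Br2, NaOAc, AcOH, rt
Reagents that add atoms: bromine BrBr
Why: bromine should add across the only hydrogen-bearing quinone double bond and acetate-induced loss of HBr (addition–elimination, as in the bromination of 2,3-dimethoxy-5-methyl-1,4-benzoquinone) then gives the bromoquinone, the unactivated phenyl ring and the vinylogous ester being left alone.

Step 5
Reactants: 12 3-(2-methoxyphenyl)propanal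
Product: 13 1-(but-3-yn-1-yl)-2-methoxybenzene
Conditions: dimethyl (1-diazo-2-oxopropyl)phosphonate, K2CO3, MeOH, rt
Reagents that add atoms: dimethyl (1-diazo-2-oxopropyl)phosphonate COP(=O)(OC)C(=[N+]=[N-])C(C)=O
Why: Ohira–Bestmann (Seyferth–Gilbert) homologation should convert the enolisable aldehyde into the terminal alkyne under mild basic conditions.

Step 6
Reactants: 13 1-(but-3-yn-1-yl)-2-methoxybenzene; 1 dimethyl squarate
Product: 16 2,3-dimethoxy-4-[4-(2-methoxyphenyl)but-1-yn-1-yl]-4-(trimethylsilyloxy)cyclobut-2-en-1-one (racemic), via lithium acetylide 14 (not isolated), via lithium alkoxide 15 (not isolated)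
Conditions: 13, n-BuLi, THF, −78 °C; then 1, −78 °C; then TMSCl, −78 → 0 °C
Reagents that add atoms: chlorotrimethylsilane C[Si](C)(C)Cl
Why: deprotonation of the alkyne, 1,2-addition of the acetylide to one squarate carbonyl and in situ O-silylation of the tertiary alkoxide (alkynyl addition to a squarate with silyl trapping) should give 16, whose racemic carbinol centre is destroyed in step 9.

Step 7
Reactants: 16 2,3-dimethoxy-4-[4-(2-methoxyphenyl)but-1-yn-1-yl]-4-(trimethylsilyloxy)cyclobut-2-en-1-one
Product: 19 2-methoxy-4-[4-(2-methoxyphenyl)but-1-yn-1-yl]-3-methyl-4-(trimethylsilyloxy)cyclobut-2-en-1-one (racemic), via lithium alkoxide 17 (not isolated), via trifluoroacetate 18 (not isolated)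
Conditions: MeLi, THF, −78 °C; then (CF3CO)2O, −78 °C; then H2O, 0 °C
Reagents that add atoms: methyllithium [Li]C; water O
Why: MeLi should add 1,2 to the only carbonyl, and trifluoroacetylation of the new tertiary alkoxide (the silyl ether cannot leave) triggers ionisation and hydrolysis at the distal methoxy-bearing carbon, the sequential-addition/1,3-carbonyl-transposition protocol of squarate chemistry that places the methyl group next to the carbinol carbon.

Step 8
Reactants: 19 2-methoxy-4-[4-(2-methoxyphenyl)but-1-yn-1-yl]-3-methyl-4-(trimethylsilyloxy)cyclobut-2-en-1-one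
Product: 20 4-hydroxy-2-methoxy-4-[4-(2-methoxyphenyl)but-1-yn-1-yl]-3-methylcyclobut-2-en-1-one (racemic)
Conditions: citric acid (cat.), MeOH, 0 °C → rt
Reagents that add atoms: none
Why: acid-catalysed methanolysis (silyl ether cleavage), under conditions too mild to ionise the tertiary propargylic carbinol, should free the hydroxyl group needed for stannylation.

Step 9
Reactants: 20 4-hydroxy-2-methoxy-4-[4-(2-methoxyphenyl)but-1-yn-1-yl]-3-methylcyclobut-2-en-1-one; 11 5-bromo-2-methoxy-3-methyl-6-(2-phenylethyl)cyclohexa-2,5-diene-1,4-dione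
Product: 23 2-methoxy-5-[4-methoxy-5-methyl-3,6-dioxo-2-(2-phenylethyl)cyclohexa-1,4-dien-1-yl]-6-[2-(2-methoxyphenyl)ethyl]-3-methylcyclohexa-2,5-diene-1,4-dione, via stannyl ether 21 (not isolated), via stannylquinone 22 (not isolated)
Conditions: Bu3SnOMe, PhMe, rt (MeOH removed); 110 °C; then 11, Pd2(dba)3 (5 mol %), tri(2-furyl)phosphine (20 mol %), CuI (10 mol %), DMF, 50 °C
Reagents that add atoms: none
Why: Bu3SnOMe converts the tertiary alcohol into stannyl ether 21; on heating, 4π-conrotatory opening of the four-membered ring (O–Sn rotating outward, alkyne inward) gives an enynylketene whose ketene carbon bonds to the distal alkyne carbon, the Bu3Sn group shifts from O4 to the C5 σ-radical of the resulting quinoid diradical to give stannylquinone 22, and 22 then undergoes Stille coupling with 11 (oxidative addition of zerovalent palladium into C–Br, tin-to-copper-to-palladium transmetalation, reductive elimination). The closest known reaction types are the Moore rearrangement of 4-alkynyl-4-(stannyloxy)cyclobutenones to stannylquinones and the Pd/CuI-cocatalysed Stille coupling of stannylquinones with sp2 halides, here telescoped. Ring A is the only ring closed, by C1–C6 bond formation of the enynylketene in the six-membered (quinone-forming) mode rather than the five-membered (alkylidenecyclopentenedione) mode, which the alkyl, non-radical-stabilising substituent on the alkyne secures. No stereocentre is created: the carbinol centre of 20 is destroyed and the new C5–C1' axis has no defined configuration in the target. The step needs outward rotation of the oxygen substituent (secured by its donor character), tin transfer to C5 faster than attack of that radical on the pendant anisole ring (secured by the weak O–Sn bond held next to C5) and cross- rather than homo-coupling (secured by the Sn/Br pairing).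

Step 10
Reactants: 23 2-methoxy-5-[4-methoxy-5-methyl-3,6-dioxo-2-(2-phenylethyl)cyclohexa-1,4-dien-1-yl]-6-[2-(2-methoxyphenyl)ethyl]-3-methylcyclohexa-2,5-diene-1,4-dione
Product: 25 2-hydroxy-5-[4-hydroxy-5-methyl-3,6-dioxo-2-(2-phenylethyl)cyclohexa-1,4-dien-1-yl]-6-[2-(2-methoxyphenyl)ethyl]-3-methylcyclohexa-2,5-diene-1,4-dione (target), via disodium salt 24 (not isolated)
Conditions: NaOH (aq), THF, 0 °C → rt; then HCl (aq)
Reagents that add atoms: sodium hydroxide [Na+].[OH-]
Why: hydroxide should add to the methoxy-bearing β-carbon of each vinylogous ester and expel methoxide (addition–elimination hydrolysis of 2-methoxy-1,4-benzoquinones), the anisole ether being inert, and acidification of the dianion gives the bis(hydroxyquinone).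

**Compound list**

1 | dimethyl squarate (3,4-dimethoxycyclobut-3-ene-1,2-dione) | COC1=C(OC)C(=O)C1=O | starting material
2 | lithium 2,3-dimethoxy-1-methyl-4-oxocyclobut-2-en-1-olate (racemic; not isolated) | [Li+].[O-]C1(C)C(OC)=C(OC)C1=O | intermediate
3 | 3-methoxy-4-methylcyclobut-3-ene-1,2-dione | CC1=C(OC)C(=O)C1=O | intermediate
4 | 2-bromo-4-phenylbut-1-ene | C=C(Br)CCc1ccccc1 | starting material
5 | (4-phenylbut-1-en-2-yl)lithium (not isolated) | [Li]C(=C)CCc1ccccc1 | intermediate
6 | lithium 2-methoxy-3-methyl-4-oxo-1-(4-phenylbut-1-en-2-yl)cyclobut-2-en-1-olate (racemic; not isolated) | [Li+].[O-]C1(C(=C)CCc2ccccc2)C(OC)=C(C)C1=O | intermediate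
7 | 4-hydroxy-3-methoxy-2-methyl-4-(4-phenylbut-1-en-2-yl)cyclobut-2-en-1-one (racemic) | O=C1C(C)=C(OC)C1(O)C(=C)CCc1ccccc1 | intermediate
8 | 2-methoxy-3-methyl-6-(2-phenylethyl)benzene-1,4-diol (not isolated) | Oc1c(C)c(OC)c(O)c(CCc2ccccc2)c1 | intermediate
9 | 2-methoxy-3-methyl-6-(2-phenylethyl)cyclohexa-2,5-diene-1,4-dione | O=C1C(C)=C(OC)C(=O)C(CCc2ccccc2)=C1 | intermediate
10 | trans-5,6-dibromo-2-methoxy-3-methyl-6-(2-phenylethyl)cyclohex-2-ene-1,4-dione (bromines on opposite faces; racemic, one enantiomer drawn; not isolated) | Br[C@@H]1C(=O)C(C)=C(OC)C(=O)[C@]1(Br)CCc1ccccc1 | intermediate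
11 | 5-bromo-2-methoxy-3-methyl-6-(2-phenylethyl)cyclohexa-2,5-diene-1,4-dione | O=C1C(C)=C(OC)C(=O)C(CCc2ccccc2)=C1Br | intermediate
12 | 3-(2-methoxyphenyl)propanal | COc1ccccc1CCC=O | starting material
13 | 1-(but-3-yn-1-yl)-2-methoxybenzene | COc1ccccc1CCC#C | intermediate
14 | [4-(2-methoxyphenyl)but-1-yn-1-yl]lithium (not isolated) | [Li]C#CCCc1ccccc1OC | intermediate
15 | lithium 2,3-dimethoxy-1-[4-(2-methoxyphenyl)but-1-yn-1-yl]-4-oxocyclobut-2-en-1-olate (racemic; not isolated) | [Li+].[O-]C1(C#CCCc2ccccc2OC)C(OC)=C(OC)C1=O | intermediate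
16 | 2,3-dimethoxy-4-[4-(2-methoxyphenyl)but-1-yn-1-yl]-4-(trimethylsilyloxy)cyclobut-2-en-1-one (racemic) | COC1=C(OC)C(O[Si](C)(C)C)(C#CCCc2ccccc2OC)C1=O | intermediate
17 | lithium 2,3-dimethoxy-4-[4-(2-methoxyphenyl)but-1-yn-1-yl]-1-methyl-4-(trimethylsilyloxy)cyclobut-2-en-1-olate (racemic mixture of cis and trans isomers, both converge; not isolated) | [Li+].[O-]C1(C)C(OC)=C(OC)C1(O[Si](C)(C)C)C#CCCc1ccccc1OC | intermediate
18 | 2,3-dimethoxy-4-[4-(2-methoxyphenyl)but-1-yn-1-yl]-1-methyl-4-(trimethylsilyloxy)cyclobut-2-en-1-yl trifluoroacetate (racemic mixture of cis and trans isomers, both converge; not isolated) | FC(F)(F)C(=O)OC1(C)C(OC)=C(OC)C1(O[Si](C)(C)C)C#CCCc1ccccc1OC | intermediate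
19 | 2-methoxy-4-[4-(2-methoxyphenyl)but-1-yn-1-yl]-3-methyl-4-(trimethylsilyloxy)cyclobut-2-en-1-one (racemic) | O=C1C(OC)=C(C)C1(O[Si](C)(C)C)C#CCCc1ccccc1OC | intermediate
20 | 4-hydroxy-2-methoxy-4-[4-(2-methoxyphenyl)but-1-yn-1-yl]-3-methylcyclobut-2-en-1-one (racemic) | O=C1C(OC)=C(C)C1(O)C#CCCc1ccccc1OC | intermediate
21 | 2-methoxy-4-[4-(2-methoxyphenyl)but-1-yn-1-yl]-3-methyl-4-(tributylstannyloxy)cyclobut-2-en-1-one (racemic; not isolated) | O=C1C(OC)=C(C)C1(O[Sn](CCCC)(CCCC)CCCC)C#CCCc1ccccc1OC | intermediate
22 | 2-methoxy-6-[2-(2-methoxyphenyl)ethyl]-3-methyl-5-(tributylstannyl)cyclohexa-2,5-diene-1,4-dione (not isolated) | O=C1C(OC)=C(C)C(=O)C([Sn](CCCC)(CCCC)CCCC)=C1CCc1ccccc1OC | intermediate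
23 | 2-methoxy-5-[4-methoxy-5-methyl-3,6-dioxo-2-(2-phenylethyl)cyclohexa-1,4-dien-1-yl]-6-[2-(2-methoxyphenyl)ethyl]-3-methylcyclohexa-2,5-diene-1,4-dione | O=C1C(OC)=C(C)C(=O)C(C2=C(CCc3ccccc3)C(=O)C(OC)=C(C)C2=O)=C1CCc1ccccc1OC | intermediate
24 | disodium salt (bis-enolate) of 25 (not isolated) | [Na+].[Na+].COc1ccccc1CCC1=C(C2=C(CCc3ccccc3)C(=O)C([O-])=C(C)C2=O)C(=O)C(C)=C([O-])C1=O | intermediate
25 | 2-hydroxy-5-[4-hydroxy-5-methyl-3,6-dioxo-2-(2-phenylethyl)cyclohexa-1,4-dien-1-yl]-6-[2-(2-methoxyphenyl)ethyl]-3-methylcyclohexa-2,5-diene-1,4-dione | COc1ccccc1CCC1=C(C2=C(CCc3ccccc3)C(=O)C(O)=C(C)C2=O)C(=O)C(C)=C(O)C1=O | target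

**Step count and risks**

Total step count: 10. Longest linear sequence: 6 steps (steps 5–10; the ring B arm, steps 1–4, joins in step 9 and is equally six steps to the target).

Steps most likely to fail:

1. Step 9. Transmetalation from tin (through copper) to palladium between two fully substituted, electron-poor quinone carbons may be slower than protodestannylation, homocoupling and electron transfer to the bromoquinone. The tin shift must also outrun cyclisation of the C5 radical onto the pendant anisole ring. The fallback takes the second quinone out of the coupling; it sets out from 9 and 22 and comes back at 23. Quinone 9 is reduced (Na2S2O4, H2O/Et2O) to hydroquinone 8 and methylated (Me2SO4, K2CO3, acetone) to 1,3,4-trimethoxy-2-methyl-5-(2-phenylethyl)benzene F1. Iodination of its only free ring position (N-iodosuccinimide, CF3CO2H cat., MeCN) gives 1-iodo-2,4,5-trimethoxy-3-methyl-6-(2-phenylethyl)benzene F2. Stannylquinone 22, made from 20 as in the first half of step 9 and isolated, is joined to F2 by Stille coupling (Pd2(dba)3, tri(2-furyl)phosphine, CuI, DMF; aryl iodides are the established partners of stannylquinones) to give 2-methoxy-6-[2-(2-methoxyphenyl)ethyl]-3-methyl-5-[2,4,5-trimethoxy-3-methyl-6-(2-phenylethyl)phenyl]cyclohexa-2,5-diene-1,4-dione F3. Oxidative demethylation of the para-dimethoxy pair of the new ring with (NH4)2Ce(NO3)6 in MeCN/H2O returns 23.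

2. Step 7. Ionisation after trifluoroacetylation may not stay at the methyl carbinol: loss of the silyl group or ionisation at the propargylic carbon would scramble the substitution pattern, and MeLi may attack silicon. The fallback controls regiochemistry through a cyclobutenedione monoketal instead of a protecting group; it sets out from 1 and 13 and comes back at 20. MeLi addition to 1 and NH4Cl work-up give 4-hydroxy-2,3-dimethoxy-4-methylcyclobut-2-en-1-one F4. 1,2-Bis(trimethylsilyloxy)ethane with catalytic TMSOTf (THF, −78 °C → rt) ionises the carbinol and traps the cation at the far methoxy carbon, giving the monoketal 3-methoxy-2-methyl-5,8-dioxaspiro[3.4]oct-2-en-1-one F5, in which the ketal sits next to C–OMe and the free carbonyl next to C–CH3. Lithium acetylide 14 (from 13, n-BuLi) adds to that only carbonyl to give 3-methoxy-1-[4-(2-methoxyphenyl)but-1-yn-1-yl]-2-methyl-5,8-dioxaspiro[3.4]oct-2-en-1-ol F6. Dilute H2SO4 in wet THF removes the ketal and returns 20.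

3. Step 10. Hydroxide may attack the biquinone elsewhere than at the two methoxy-bearing carbons (conjugate addition at the chain-bearing carbons, redox disproportionation, ring contraction of the hydroxyquinone anions), eroding the material. The fallback cleaves the O–CH3 bonds instead of the ring C–O bonds; it sets out from 23 and comes back at 25. BCl3 in CH2Cl2 at −78 °C chelates each quinone carbonyl with its neighbouring methoxy oxygen, and chloride removes the methyl group to give the bis(dichloroboryl) ether F7. Aqueous work-up gives 25. The anisole, which has no ortho carbonyl, should stay methylated at this temperature.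

**Further compounds**

F1 | step 9 | 1,3,4-trimethoxy-2-methyl-5-(2-phenylethyl)benzene | COc1c(C)c(OC)c(OC)c(CCc2ccccc2)c1
F2 | step 9 | 1-iodo-2,4,5-trimethoxy-3-methyl-6-(2-phenylethyl)benzene | COc1c(C)c(OC)c(OC)c(CCc2ccccc2)c1I
F3 | step 9 | 2-methoxy-6-[2-(2-methoxyphenyl)ethyl]-3-methyl-5-[2,4,5-trimethoxy-3-methyl-6-(2-phenylethyl)phenyl]cyclohexa-2,5-diene-1,4-dione | O=C1C(OC)=C(C)C(=O)C(c2c(OC)c(C)c(OC)c(OC)c2CCc2ccccc2)=C1CCc1ccccc1OC
F4 | step 7 | 4-hydroxy-2,3-dimethoxy-4-methylcyclobut-2-en-1-one (racemic) | CC1(O)C(OC)=C(OC)C1=O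
F5 | step 7 | 3-methoxy-2-methyl-5,8-dioxaspiro[3.4]oct-2-en-1-one | CC1=C(OC)C2(OCCO2)C1=O
F6 | step 7 | 3-methoxy-1-[4-(2-methoxyphenyl)but-1-yn-1-yl]-2-methyl-5,8-dioxaspiro[3.4]oct-2-en-1-ol (racemic) | CC1=C(OC)C2(OCCO2)C1(O)C#CCCc1ccccc1OC
F7 | step 10 | bis(dichloroboryl) ether of 25 | COc1ccccc1CCC1=C(C2=C(CCc3ccccc3)C(=O)C(OB(Cl)Cl)=C(C)C2=O)C(=O)C(C)=C(OB(Cl)Cl)C1=O
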